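## Retrosynthetic overview

1. The angelate is put on last. Before that, the enone comes from alkene isomerisation and allylic oxidation of a tricyclic exo‑methylene core.
2. The seven‑membered ring is closed through the C1–C11 bond: a tertiary radical (from a selenide) adds to the tosylhydrazone of a bicyclo[3.1.1]heptan‑6‑one and N2 is lost, so the former C=O carbon becomes the cyclobutane CH.
3. The cyclobutane and the six‑membered ring form together by an intramolecular vinylketene–alkene [2+2] of an open‑chain (2E,6E)‑dienoic acid. The 6E geometry and the C8 silyloxy centre set C2, C6 and C7.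
4. The open‑chain acid comes from an Evans–Tishchenko reduction with tiglaldehyde (tiglate on O10, sets C8), a Zn–ProPhenol aldol (sets C10), a Wittig reaction and ozonolysis of methyl geranate.
5. Ring order: cyclobutane and cyclohexane in one operation, then the cycloheptane.

Assumption: locants are farnesane‑type (chain C1…C11, methyls on C3 and C7, two on C11); in these locants the target is (1S,2R,6R,7R,8R,10R), with cyclobutane C1–C2–C7–C6, the (Z)‑2‑methylbut‑2‑enoate (angelate) on O8 and the (E)‑isomer (tiglate) on O10.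

## Route

Step 1
Reactants: 1 methyl geranate
Product: 3 methyl (2E)-3-methyl-6-oxohex-2-enoate, via secondary ozonide 2 (not isolated)
Conditions: O3 (1.0 equiv), CH2Cl2, −78 °C; then Me2S, −78 °C → rt
Reagents that add atoms: ozone, [O-][O+]=O
Why: Ozonolysis is chemoselective for the electron‑rich trisubstituted C6=C7 alkene over the conjugated enoate, and reductive work‑up gives the aldehyde.

Step 2
Reactants: 3 methyl (2E)-3-methyl-6-oxohex-2-enoate; 4 3-(triphenyl-λ5-phosphanylidene)butan-2-one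
Product: 5 methyl (2E,6E)-3,7-dimethyl-8-oxonona-2,6-dienoate
Conditions: PhMe, 90 °C
Reagents that add atoms: none
Why: Wittig olefination with a stabilised α‑methyl keto ylide reacts only at the aldehyde and gives the (E)‑trisubstituted enone.

Step 3
Reactants: 6 2-methylpropanal
Product: 7 2-methyl-2-(phenylselanyl)propanal
Conditions: PhSeCl, EtOAc, rt
Reagents that add atoms: benzeneselenenyl chloride, Cl[Se]c1ccccc1
Why: Electrophilic α‑selenenylation of the aldehyde enol stops cleanly at the mono‑selenide because there is only one α‑hydrogen.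

Step 4
Reactants: 5 methyl (2E,6E)-3,7-dimethyl-8-oxonona-2,6-dienoate; 7 2-methyl-2-(phenylselanyl)propanal
Product: 8 methyl (2E,6E,10R)-10-hydroxy-3,7,11-trimethyl-8-oxo-11-(phenylselanyl)dodeca-2,6-dienoate
Conditions: (S,S)-ProPhenol (10 mol %), Et2Zn (20 mol %), 4 Å MS, THF, 0 °C
Reagents that add atoms: none
Why: Direct catalytic asymmetric aldol (dinuclear zinc–ProPhenol) in which the zinc enolate of the methyl ketone adds to the Re face of non‑enolisable aldehyde 7 and sets C10 as R (ligand antipode chosen for this sense).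

Step 5
Reactants: 8 the (10R)-β-hydroxy enone; 9 tiglaldehyde [(2E)-2-methylbut-2-enal]
Product: 10 methyl (2E,6E,8R,10R)-8-hydroxy-3,7,11-trimethyl-10-{[(2E)-2-methylbut-2-enoyl]oxy}-11-(phenylselanyl)dodeca-2,6-dienoate
Conditions: SmI2 (30 mol %), 9 (4 equiv), THF, −10 °C
Reagents that add atoms: none
Why: Evans–Tishchenko reduction, in which the samarium‑bound hemiacetal of 9 delivers hydride intramolecularly to the C8 ketone through a chair transition state, gives the 1,3‑anti (8R) alcohol and leaves the tigloyl group on O10.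

Step 6
Reactants: 10 the (8R,10R)-hydroxy tiglate
Product: 11 methyl (2E,6E,8R,10R)-8-{[tert-butyl(dimethyl)silyl]oxy}-3,7,11-trimethyl-10-{[(2E)-2-methylbut-2-enoyl]oxy}-11-(phenylselanyl)dodeca-2,6-dienoate
Conditions: TBSOTf, 2,6-lutidine, CH2Cl2, −78 °C
Reagents that add atoms: tert-butyldimethylsilyl trifluoromethanesulfonate, CC(C)(C)[Si](C)(C)OS(=O)(=O)C(F)(F)F
Why: Silylation of the free allylic alcohol masks O8 for the ketene step and supplies the bulky group that later steers the cycloaddition.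

Step 7
Reactants: 11 the silyl ether methyl ester
Product: 12 (2E,6E,8R,10R)-8-{[tert-butyl(dimethyl)silyl]oxy}-3,7,11-trimethyl-10-{[(2E)-2-methylbut-2-enoyl]oxy}-11-(phenylselanyl)dodeca-2,6-dienoic acid
Conditions: Me3SnOH, ClCH2CH2Cl, 70 °C; then 1 M HCl (work-up)
Reagents that add atoms: trimethyltin hydroxide, C[Sn](C)(C)O
Why: Tin‑hydroxide ester hydrolysis cleaves the unhindered methyl ester much faster than the hindered secondary α‑branched tiglate, and the neutral conditions spare the silyl ether and selenide.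

Step 8
Reactants: 12 the dienoic acid
Product: 15 (1R,5S,7S)-7-[(1R,3R)-1-{[tert-butyl(dimethyl)silyl]oxy}-4-methyl-3-{[(2E)-2-methylbut-2-enoyl]oxy}-4-(phenylselanyl)pentyl]-7-methyl-2-methylidenebicyclo[3.1.1]heptan-6-one, via acid chloride 13 (not isolated), via vinylketene 14 (not isolated)
Conditions: Me2C=C(Cl)NMe2, CH2Cl2, 0 °C → rt; then slow addition to Et3N, PhMe, 110 °C (high dilution)
Reagents that add atoms: none
Why: Intramolecular vinylketene–alkene [2+2] cycloaddition in which the ketene carbonyl carbon bonds to the less substituted C6 and the ketene α‑carbon to C7 (crossed, bicyclo[3.1.1] mode); addition is suprafacial on the 6E alkene, so the C7 methyl ends syn and the chain anti to the C3–C5 bridge, and the ketene is expected to add to the face anti to the bulky C8 silyloxy group (H8 eclipsing the C7 methyl), giving the farnesane (2R,6S,7S) centres.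

Step 9
Reactants: 15 the bicyclic cyclobutanone
Product: 16 N'-tosylhydrazone of 15 at the ring C=O (E/Z mixture)
Conditions: TsNHNH2, MeOH, 40 °C
Reagents that add atoms: 4-methylbenzenesulfonohydrazide, Cc1ccc(cc1)S(=O)(=O)NN
Why: Hydrazone condensation works on the strained, non‑enolisable cyclobutanone, and all other groups are inert to it.

Step 10
Reactants: 16 the tosylhydrazone
Product: 19 tricyclic exo-methylene silyl ether (farnesane locants 1R,2R,6R,7S,8R,10R: cyclobutane C1–C2–C7–C6 bridged by C3(=CH2)–C4–C5 on one face and C8(OTBS)–C9–C10(O-tigloyl)–C11(Me)2 on the other; C7-Me and H-1 on the C3–C5 face), via cyclised sulfonylhydrazide 17 (not isolated), via monoalkyl diazene 18 (not isolated)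
Conditions: Bu3SnH (syringe pump), AIBN, PhH, 80 °C; then NaOAc, EtOH, 70 °C
Reagents that add atoms: none
Why: Proposed new method: Bu3Sn• abstracts PhSe to give the tertiary C11 radical, which adds to the hydrazone carbon C1 from the only face the anti tether can reach and so closes the seven‑membered ring, the hydrazinyl radical takes H from Bu3SnH, and base then expels sulfinate to a diazene that loses N2 to leave C1–H (configuration fixed by the bridge); the closest known reaction types are radical cyclisations onto N‑aziridinyl imines and hydrogen‑atom‑transfer alkene–tosylhydrazone reductive couplings.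

Step 11
Reactants: 19 the tricyclic exo-methylene compound
Product: 20 tricyclic endo-alkene silyl ether (farnesane locants 1R,2R,6R,7S,8R,10R; C3(Me)=C4, C5 = CH2)
Conditions: RhCl3·3H2O (5 mol %), EtOH, 70 °C
Reagents that add atoms: none
Why: Rhodium‑hydride alkene isomerisation moves the exocyclic alkene to the more stable trisubstituted endocyclic position (as β‑pinene to α‑pinene), and it cannot move toward the bridgehead.

Step 12
Reactants: 20 the tricyclic endo-alkene
Product: 21 tricyclic enone silyl ether (farnesane locants 1S,2R,6R,7R,8R,10R; C5=O, C3(Me)=C4, 8-OTBS, 10-O-tigloyl)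
Conditions: Rh2(cap)4 (1 mol %), t-BuOOH (70 % aq.), K2CO3, CH2Cl2, rt
Reagents that add atoms: tert-butyl hydroperoxide, CC(C)(C)OO
Why: Dirhodium caprolactamate/TBHP allylic oxidation converts the ring allylic CH2 (C5) into the enone (as α‑pinene to verbenone), and the conjugated tiglate is deactivated toward it.

Step 13
Reactants: 21 the enone silyl ether
Product: 22 tricyclic hydroxy enone (farnesane locants 1S,2R,6R,7R,8R,10R; 8-OH, 10-O-tigloyl)
Conditions: HF·pyridine, THF, 0 °C → rt
Reagents that add atoms: none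
Why: Fluoride desilylation frees O8 without touching the enone or the tiglate.

Step 14
Reactants: 22 the tricyclic hydroxy enone; 23 angelic acid [(2Z)-2-methylbut-2-enoic acid]
Product: 25 CNP0236543.2 (farnesane locants 1S,2R,6R,7R,8R,10R; 8-O-angeloyl, 10-O-tigloyl tricyclic enone), via mixed anhydride 24 (not isolated)
Conditions: 23, 2,4,6-Cl3C6H2COCl, Et3N, PhMe, rt; then 22, PhMe, 80 °C (no DMAP)
Reagents that add atoms: none
Why: Yamaguchi‑type acylation through the preformed mixed anhydride esterifies the hindered O8, and omitting a nucleophilic catalyst keeps the (Z)‑geometry of the angelate.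

## Compound list

1 | methyl geranate, methyl (2E)-3,7-dimethylocta-2,6-dienoate | COC(=O)/C=C(\C)CCC=C(C)C | starting material
2 | methyl (2E)-5-(5,5-dimethyl-1,2,4-trioxolan-3-yl)-3-methylpent-2-enoate (secondary ozonide) | COC(=O)/C=C(\C)CCC1OOC(C)(C)O1 | intermediate
3 | methyl (2E)-3-methyl-6-oxohex-2-enoate | COC(=O)/C=C(\C)CCC=O | intermediate
4 | 3-(triphenyl-λ5-phosphanylidene)butan-2-one | CC(=O)C(C)=P(c1ccccc1)(c1ccccc1)c1ccccc1 | starting material
5 | methyl (2E,6E)-3,7-dimethyl-8-oxonona-2,6-dienoate | COC(=O)/C=C(\C)CC/C=C(\C)C(C)=O | intermediate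
6 | 2-methylpropanal | CC(C)C=O | starting material
7 | 2-methyl-2-(phenylselanyl)propanal | CC(C)(C=O)[Se]c1ccccc1 | intermediate
8 | methyl (2E,6E,10R)-10-hydroxy-3,7,11-trimethyl-8-oxo-11-(phenylselanyl)dodeca-2,6-dienoate | COC(=O)/C=C(\C)CC/C=C(\C)C(=O)C[C@@H](O)C(C)(C)[Se]c1ccccc1 | intermediate
9 | tiglaldehyde, (2E)-2-methylbut-2-enal | C/C=C(\C)C=O | starting material
10 | methyl (2E,6E,8R,10R)-8-hydroxy-3,7,11-trimethyl-10-{[(2E)-2-methylbut-2-enoyl]oxy}-11-(phenylselanyl)dodeca-2,6-dienoate | COC(=O)/C=C(\C)CC/C=C(\C)[C@H](O)C[C@@H](OC(=O)/C(C)=C/C)C(C)(C)[Se]c1ccccc1 | intermediate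
11 | methyl (2E,6E,8R,10R)-8-{[tert-butyl(dimethyl)silyl]oxy}-3,7,11-trimethyl-10-{[(2E)-2-methylbut-2-enoyl]oxy}-11-(phenylselanyl)dodeca-2,6-dienoate | COC(=O)/C=C(\C)CC/C=C(\C)[C@H](O[Si](C)(C)C(C)(C)C)C[C@@H](OC(=O)/C(C)=C/C)C(C)(C)[Se]c1ccccc1 | intermediate
12 | (2E,6E,8R,10R)-8-{[tert-butyl(dimethyl)silyl]oxy}-3,7,11-trimethyl-10-{[(2E)-2-methylbut-2-enoyl]oxy}-11-(phenylselanyl)dodeca-2,6-dienoic acid | OC(=O)/C=C(\C)CC/C=C(\C)[C@H](O[Si](C)(C)C(C)(C)C)C[C@@H](OC(=O)/C(C)=C/C)C(C)(C)[Se]c1ccccc1 | intermediate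
13 | acid chloride of 12 | ClC(=O)/C=C(\C)CC/C=C(\C)[C@H](O[Si](C)(C)C(C)(C)C)C[C@@H](OC(=O)/C(C)=C/C)C(C)(C)[Se]c1ccccc1 | intermediate
14 | vinylketene, (6E,8R,10R)-8-{[tert-butyl(dimethyl)silyl]oxy}-7,11-dimethyl-3-methylidene-10-{[(2E)-2-methylbut-2-enoyl]oxy}-11-(phenylselanyl)dodeca-1,6-dien-1-one | O=C=CC(=C)CC/C=C(\C)[C@H](O[Si](C)(C)C(C)(C)C)C[C@@H](OC(=O)/C(C)=C/C)C(C)(C)[Se]c1ccccc1 | intermediate
15 | (1R,5S,7S)-7-[(1R,3R)-1-{[tert-butyl(dimethyl)silyl]oxy}-4-methyl-3-{[(2E)-2-methylbut-2-enoyl]oxy}-4-(phenylselanyl)pentyl]-7-methyl-2-methylidenebicyclo[3.1.1]heptan-6-one (farnesane locants 2R,6S,7S,8R,10R; chain anti to the C3–C5 bridge) | O=C1[C@H]2CCC(=C)[C@@H]1[C@@]2(C)[C@H](O[Si](C)(C)C(C)(C)C)C[C@@H](OC(=O)/C(C)=C/C)C(C)(C)[Se]c1ccccc1 | intermediate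
16 | N'-tosylhydrazone of 15 (farnesane locants 2R,6S,7S,8R,10R; C=N geometry unspecified) | Cc1ccc(cc1)S(=O)(=O)NN=C1[C@H]2CCC(=C)[C@@H]1[C@@]2(C)[C@H](O[Si](C)(C)C(C)(C)C)C[C@@H](OC(=O)/C(C)=C/C)C(C)(C)[Se]c1ccccc1 | intermediate
17 | cyclised N'-tosylhydrazide (tricycle with C1 bonded to C11 and to NH–NHTs; farnesane locants 1S,2R,6S,7S,8R,10R) | CC(C)(C)[Si](C)(C)O[C@@H]1C[C@@H](OC(=O)/C(C)=C/C)C(C)(C)[C@]2(NNS(=O)(=O)c4ccc(C)cc4)[C@H]3CCC(=C)[C@@H]2[C@]31C | intermediate
18 | monoalkyl diazene (tricycle with C1–N=NH; farnesane locants 1S,2R,6S,7S,8R,10R) | CC(C)(C)[Si](C)(C)O[C@@H]1C[C@@H](OC(=O)/C(C)=C/C)C(C)(C)[C@]2(N=N)[C@H]3CCC(=C)[C@@H]2[C@]31C | intermediate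
19 | tricyclic exo-methylene silyl ether (farnesane locants 1R,2R,6R,7S,8R,10R; 3-methylidene, 7-Me, 11,11-Me2, 8-OTBS, 10-O-tigloyl) | CC(C)(C)[Si](C)(C)O[C@@H]1C[C@@H](OC(=O)/C(C)=C/C)C(C)(C)[C@@H]2[C@H]3CCC(=C)[C@@H]2[C@]31C | intermediate
20 | tricyclic endo-alkene silyl ether (farnesane locants 1R,2R,6R,7S,8R,10R; C3(Me)=C4) | CC(C)(C)[Si](C)(C)O[C@@H]1C[C@@H](OC(=O)/C(C)=C/C)C(C)(C)[C@@H]2[C@H]3CC=C(C)[C@@H]2[C@]31C | intermediate
21 | tricyclic enone silyl ether (farnesane locants 1S,2R,6R,7R,8R,10R; C5=O, 8-OTBS, 10-O-tigloyl) | CC(C)(C)[Si](C)(C)O[C@@H]1C[C@@H](OC(=O)/C(C)=C/C)C(C)(C)[C@@H]2[C@H]3C(=O)C=C(C)[C@@H]2[C@]31C | intermediate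
22 | tricyclic hydroxy enone (farnesane locants 1S,2R,6R,7R,8R,10R; 8-OH, 10-O-tigloyl) | O[C@@H]1C[C@@H](OC(=O)/C(C)=C/C)C(C)(C)[C@@H]2[C@H]3C(=O)C=C(C)[C@@H]2[C@]31C | intermediate
23 | angelic acid, (2Z)-2-methylbut-2-enoic acid | C/C=C(/C)C(=O)O | starting material
24 | (2Z)-2-methylbut-2-enoic 2,4,6-trichlorobenzoic anhydride | C/C=C(/C)C(=O)OC(=O)c1c(Cl)cc(Cl)cc1Cl | intermediate
25 | CNP0236543.2 (farnesane locants 1S,2R,6R,7R,8R,10R; 8-O-angeloyl, 10-O-tigloyl tricyclic enone) | C/C=C(/C)C(=O)O[C@@H]1C[C@@H](OC(=O)/C(C)=C/C)C(C)(C)[C@@H]2[C@H]3C(=O)C=C(C)[C@@H]2[C@]31C | target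

## Step count and risks

Total steps: 14. Longest linear sequence: 13 (steps 1, 2 and 4–14; step 3 is a one‑step side branch).

Most likely to fail, first: step 8. The (2+2) mode and the C7 configuration are dependable for 6E vinylketene precursors. The facial bias from the C8 silyloxy centre is not: sterics (silyloxy anti) favour 15, an inside‑alkoxy preference would favour its diastereomer, and the alkene is congested. A minor endo‑alkene isomer of 15 would converge at step 11. The fallback sets out from acid 12 and puts the face under auxiliary control. Acid 12 is coupled (through acid chloride 13) with enantiopure trans-2,5-dimethylpyrrolidine to give the amide F1. Tf2O and 2,6-di-tert-butyl-4-methylpyridine in ClCH2CH2Cl (0 → 60 °C) convert it into the vinylketeniminium triflate F2. This more electrophilic cumulene undergoes the same crossed cycloaddition, with the C2‑symmetric amine shielding one face, to give the cyclobutaniminium triflate F3. Aqueous NaHCO3 hydrolysis then comes back to the route at ketone 15 (the amine enantiomer is chosen to deliver this diastereomer, matching the steric C8 bias).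

Second: step 10. The seven‑membered closure joins a quaternary and a tertiary carbon. A sulfonyl radical, if released, could add to the exocyclic methylene and open the cyclobutane. Slow 6‑endo attack of the C11 radical on the tiglate is a further competitor. The fallback sets out from ketone 15 and avoids sulfonyl species altogether. Ketone 15 is condensed with 1-amino-2-phenylaziridine (CH2Cl2, 0 °C) to give the N-aziridinyl imine F4. Bu3SnH/AIBN in benzene at 80 °C then triggers radical addition to C=N, irreversible loss of styrene and N2, and hydrogen transfer to the C1 radical, coming back directly at tricycle 19.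

Third: step 5. An enal is an unusual hydride donor for the Evans–Tishchenko reaction, and the tigloyl group could migrate between O10 and O8. The fallback sets out from aldol 8 and separates acylation from reduction. Aldol 8 is acylated with tigloyl chloride/pyridine (CH2Cl2, 0 °C) to give the 10-O-tigloyl 8-keto ester F5. Reagent‑controlled reduction of the enone with (S)-Me-CBS/catecholborane (PhMe, −78 °C) then gives the (8R) alcohol and comes back at compound 10.

## Further compounds

F1 | step 8 | trans-2,5-dimethylpyrrolidine amide of acid 12 (structures F1–F3 do not show the hand of the amine) | O=C(/C=C(\C)CC/C=C(\C)[C@H](O[Si](C)(C)C(C)(C)C)C[C@@H](OC(=O)/C(C)=C/C)C(C)(C)[Se]c1ccccc1)N1C(C)CCC1C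
F2 | step 8 | vinylketeniminium triflate derived from F1 | C=C(CC/C=C(\C)[C@H](O[Si](C)(C)C(C)(C)C)C[C@@H](OC(=O)/C(C)=C/C)C(C)(C)[Se]c1ccccc1)C=C=[N+]1C(C)CCC1C.[O-]S(=O)(=O)C(F)(F)F
F3 | step 8 | cyclobutaniminium triflate (iminium of ketone 15 with the pyrrolidine) | CC1CCC(C)[N+]1=C1[C@H]2CCC(=C)[C@@H]1[C@@]2(C)[C@H](O[Si](C)(C)C(C)(C)C)C[C@@H](OC(=O)/C(C)=C/C)C(C)(C)[Se]c1ccccc1.[O-]S(=O)(=O)C(F)(F)F
F4 | step 10 | N-(2-phenylaziridin-1-yl)imine of ketone 15 | c1ccccc1C1CN1N=C1[C@H]2CCC(=C)[C@@H]1[C@@]2(C)[C@H](O[Si](C)(C)C(C)(C)C)C[C@@H](OC(=O)/C(C)=C/C)C(C)(C)[Se]c1ccccc1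
F5 | step 5 | methyl (2E,6E,10R)-3,7,11-trimethyl-10-{[(2E)-2-methylbut-2-enoyl]oxy}-8-oxo-11-(phenylselanyl)dodeca-2,6-dienoate | COC(=O)/C=C(\C)CC/C=C(\C)C(=O)C[C@@H](OC(=O)/C(C)=C/C)C(C)(C)[Se]c1ccccc1
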